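**Plan**

- Retrosynthesis: remove the C12 octanoate, open the oxonane at C8–C9 (allylsilane onto a C9 oxocarbenium ion), the tetrahydrofuran at O–C9 (C2 hydroxyl plus C9 aldehyde) and the arm at C6–C7. The oxepane is traced to its lactone, and taking out the ring oxygen (O–C3 and O–C16, Baeyer–Villiger) leaves a trans-decalone. That is cut at C3–C4 (Michael), C14–C15 and C3–C16 (malonate annulation), then C1–C10 and C13–C14 (Diels–Alder).
- Enabling feature: in the oxepane C3–O–C16–C15–C14–C1–C2 the oxygen lies between the fully substituted C3 and the C16 methylene. The ring is therefore the cyclohexanone C3–C16–C15–C14–C1–C2 with one oxygen inserted on its more substituted side, and C3 can be built as an all-carbon quaternary centre by 1,3-dione alkylation.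
- Forward order of rings: cyclohexane (steps 1–6), carbocyclic precursor of the oxepane (7–13), oxepanone by oxygen insertion (14), its reduction to the oxepane (15–18), tetrahydrofuran acetal (20–21), oxonane (22), ester (23–24).
- Stereochemistry: C10 comes from a catalyst-controlled Diels–Alder reaction. C11, C12, C14, C1 and C3 follow by relay from C10 through its axial side chain. C2 is set by hydride delivered from the C9 hydroxyl, C3 is kept by retention in the oxygen insertion, C15 by hydrogenation of an exocyclic alkene, and C9 by the tether in the last ring closure.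

Key step: step 14

**Remarks**

- Atom numbers follow the target throughout: tetrahydrofuran O–C2–C1–C10–C9; oxonane O–C2–C3–C4–C5–C6–C7–C8–C9 (methylene on C7); cyclohexane C1–C10–C11–C12–C13–C14; oxepane C3–O–C16–C15–C14–C1–C2.
- β is the face of the carbocyclic core that carries H-1 and H-10; α is the opposite face. TBS = tert-butyldimethylsilyl, TES = triethylsilyl, Tf = trifluoromethanesulfonyl.
- Assumption: 3-(triphenylphosphoranylidene)butan-2-one and pent-1-yn-3-one are taken as purchasable; each is otherwise one step away (3-bromobutan-2-one with PPh3; pent-1-yn-3-ol with MnO2).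
- Centres that are enolisable or are destroyed later (C3 and C15 in 12–14, C15 in 24–25, C16 in 22 and 28–29, C9 in 36–37) are left undefined in the SMILES. Hydroxy ketones 17 and 19 may rest partly as cyclic hemiketals.

**Route**

Step 1
Reactants: 1 (tert-butyldimethylsilyloxy)acetaldehyde; 2 3-(triphenylphosphoranylidene)butan-2-one
Product: 3 (E)-5-(TBSO)-3-methylpent-3-en-2-one
Conditions: toluene, 80 °C
Reagents that add atoms: none
Why: Wittig olefination with a ketone-stabilised ylide gives the (E)-trisubstituted enone that holds C9 to C13 of the target.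

Step 2
Reactants: 3 (E)-5-(TBSO)-3-methylpent-3-en-2-one
Product: 4 (E)-2,5-bis(TBSO)-3-methylpenta-1,3-diene
Conditions: TBSOTf, Et3N, CH2Cl2, 0 °C
Reagents that add atoms: tert-butyldimethylsilyl triflate, CC(C)(C)[Si](C)(C)OS(=O)(=O)C(F)(F)F
Why: Soft enolisation and O-silylation of the methyl ketone on its methyl side gives the cross-conjugated 2-silyloxy diene without touching the alkene geometry.

Step 3
Reactants: 4 (E)-2,5-bis(TBSO)-3-methylpenta-1,3-diene; 5 pent-1-yn-3-one
Product: 6 1-[(6R)-4-(TBSO)-6-(TBSO-methyl)-5-methylcyclohexa-1,4-dien-1-yl]propan-1-one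
Conditions: triflimide salt of 1-(2-methylphenyl)-3,3-diphenylhexahydropyrrolo[1,2-c][1,3,2]oxazaborole (20 mol %), CH2Cl2, −78 °C
Reagents that add atoms: none
Why: Catalytic enantioselective Diels–Alder reaction of an acetylenic ketone bound to a chiral oxazaborolidinium Lewis acid; the 2-silyloxy group (para rule) and the terminal CH2OTBS group (ortho rule) both join C13 to the alkyne terminus and C10 to the acyl-bearing carbon, and the catalyst (its enantiomer chosen to give (R)-C10) shields one face of the bound ynone so that the single stereocentre C10 is set.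

Step 4
Reactants: 6 cyclohexadienyl ethyl ketone
Product: 8 α-silyloxy ketone (C12 ketone; C11 β-OTBS; C11 α-CH3), via silyloxy epoxide 7 (not isolated)
Conditions: mCPBA, NaHCO3, CH2Cl2, −20 to 0 °C
Reagents that add atoms: 3-chloroperbenzoic acid, OOC(=O)c1cccc(Cl)c1
Why: Rubottom oxidation, in which the peracid epoxidises only the electron-rich silyl enol ether on the β face, anti to the pseudoaxial C10 CH2OTBS group (held axial by allylic strain with the C1 acyl and C11 methyl groups), and a 1,4-silyl shift opens the epoxide to the ketone, fixing C11.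

Step 5
Reactants: 8 α-silyloxy ketone
Product: 9 C12 β-alcohol (C11 and C12 oxygens cis)
Conditions: NaBH4, MeOH–CH2Cl2, −78 °C
Reagents that add atoms: none
Why: Borohydride reduction of the saturated α-oxygenated C12 ketone in preference to the hindered conjugated C2 ketone; hydride should enter on the α face, anti to the pseudoaxial C11–OTBS bond (polar Felkin–Anh control reinforced by the bulk of the adjacent silyl ether, the C10 side chain being one carbon further away), which places the C12 hydroxyl cis to the C11 oxygen.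

Step 6
Reactants: 9 C12 β-alcohol
Product: 10 tris-TBS enone (1-propanoylcyclohexene; C11 β-OTBS; C12 β-OTBS; C10 α-CH2OTBS)
Conditions: TBSOTf, 2,6-lutidine, CH2Cl2, 0 °C to rt
Reagents that add atoms: tert-butyldimethylsilyl triflate, CC(C)(C)[Si](C)(C)OS(=O)(=O)C(F)(F)F
Why: Silyl triflate silylation of a hindered hydroxyl; a 1,2-silyl shift in 9 would be harmless because the reagent silylates secondary and tertiary hydroxyls alike.

Step 7
Reactants: 10 tris-TBS enone; 11 dimethyl malonate
Product: 14 trans-decalin-2,16-dione with C3 methyl (H-1 β; H-14 α), via keto ester 12 (not isolated), via keto acid 13 (not isolated)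
Conditions: NaOMe, MeOH, reflux; then aq. KOH, 70 °C; then 1 M HCl to pH 3, 40 °C
Reagents that add atoms: none
Why: Michael addition followed by Claisen (Dieckmann-type) ring closure, saponification and decarboxylation; malonate should add to C14 on the β face, anti to the pseudoaxial C10 side chain, the ethyl ketone enolate then acylates on a malonate ester to close the 1,3-dione with the C3 methyl in place, and C1 is set under equilibrating conditions with the acyl carbon equatorial and trans to C15, which gives the trans ring fusion (the equatorial C12 silyl ether is poorly aligned for vinylogous elimination).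

Step 8
Reactants: 14 trans-decalin-2,16-dione; 15 acrolein
Product: 16 C3-quaternary dione aldehyde (C3 β-CH2CH2CHO; C3 α-CH3)
Conditions: Et3N (10 mol %), CH2Cl2, 0 °C to rt
Reagents that add atoms: none
Why: Michael addition of the 2-methyl-1,3-dione enolate to acrolein; the electrophile should enter axially on the β face through a chair-like transition state, syn to H-1 and away from the axial C10 CH2OTBS group that covers the α face beside C2, so C3 receives the three-carbon arm β and keeps the methyl α (an aldehyde is chosen because it can be reduced beside the ketones, which an ester cannot).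

Step 9
Reactants: 16 dione aldehyde
Product: 17 C6 alcohol
Conditions: NaBH(OAc)3, AcOH (cat.), CH2Cl2, 0 °C to rt
Reagents that add atoms: none
Why: Chemoselective triacetoxyborohydride reduction, which reduces the aldehyde and leaves both ketones.

Step 10
Reactants: 17 C6 alcohol
Product: 18 C6 bromide (3-bromopropyl arm on C3)
Conditions: CBr4, PPh3, CH2Cl2, 0 °C
Reagents that add atoms: tetrabromomethane, BrC(Br)(Br)Br
Why: Appel bromination under neutral conditions gives an arm terminus with no carbonyl and no acidic hydrogen, so that it cannot compete with the later lactone in enolisation or hydride reduction.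

Step 11
Reactants: 18 C6 bromide
Product: 19 C9 alcohol (free hydroxymethyl on C10)
Conditions: HF·pyridine, pyridine, THF, 0 °C
Reagents that add atoms: none
Why: Buffered HF·pyridine desilylation cleaves the primary TBS ether ahead of the secondary and tertiary ones, and acidic conditions avoid alkoxide-triggered retro-Claisen opening of the 2,2-disubstituted 1,3-dione.

Step 12
Reactants: 19 C9 alcohol
Product: 20 diol (C2 β-OH with H-2 α; C9 OH; C16 ketone intact)
Conditions: Me4NBH(OAc)3, MeCN–AcOH (1:1), −20 °C to rt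
Reagents that add atoms: none
Why: Hydroxyl-directed triacetoxyborohydride reduction; the reagent reduces a ketone only after binding to a hydroxyl, and the axial C9 hydroxymethyl group lies syn-axial to the α face of C2 but far from C16, so hydride should be delivered intramolecularly to C2 from the α face to give the equatorial β-alcohol while the less hindered C16 ketone survives.

Step 13
Reactants: 20 diol
Product: 21 bis-TES ether with C16 ketone
Conditions: TESOTf, 2,6-lutidine, CH2Cl2, −78 to 0 °C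
Reagents that add atoms: triethylsilyl triflate, CC[Si](CC)(CC)OS(=O)(=O)C(F)(F)F
Why: Silyl triflate silylation protects the hindered C2 hydroxyl and the primary C9 hydroxyl in one operation and leaves no free hydroxyl or alkene for the peracid.

Step 14
Reactants: 21 bis-TES ketone
Product: 23 oxepan-2-one (oxygen between C3 and C16; C16 lactone carbonyl), via Criegee adduct 22 (not isolated)
Conditions: mCPBA, NaHCO3, CH2Cl2, 0 °C to rt
Reagents that add atoms: 3-chloroperbenzoic acid, OOC(=O)c1cccc(Cl)c1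
Why: Baeyer–Villiger oxidation: the peracid adds to the C16 carbonyl to give the tetrahedral Criegee adduct 22, and the C3–C16 bond lying antiperiplanar to the O–O bond shifts to oxygen with loss of 3-chlorobenzoate, which forms O–C3 beside O–C16 and turns the cyclohexanone into the oxepan-2-one. The closest known case is the peracid oxidation of 2,2-disubstituted 3-silyloxycyclohexanones, in which the fully substituted α-carbon migrates. The seven-membered ring arises by one-atom ring expansion through a concerted 1,2-shift inside the adduct, not by an end-to-end cyclisation, so no ring-closure constraint applies. The only stereocentre involved is C3, which becomes the tertiary ether centre with retention because the shift is suprafacial on the migrating carbon; its configuration was set in step 8. The step needs migration of C3 and not of the C15 methylene, which the higher migratory aptitude of the tertiary alkyl group should secure, and it needs chemoselectivity, which holds because 21 has no alkene or free hydroxyl and the NaHCO3 buffer spares the silyl ethers.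

Step 15
Reactants: 23 oxepan-2-one
Product: 26 α-methylene lactone (C15=CH2), via Mannich base 24 (not isolated), via ammonium iodide 25 (not isolated)
Conditions: LiN(iPr)2, THF, −78 °C; CH2=NMe2+ I−, −78 to 0 °C; then MeI, MeOH, rt; then DBU, CH2Cl2, rt
Reagents that add atoms: dimethylmethyleneiminium iodide (Eschenmoser's salt), C=[N+](C)C.[I-]
Why: Lactone α-methylenation by enolate aminomethylation, N-methylation and E1cB loss of trimethylamine; C15 is the only enolisable position.

Step 16
Reactants: 26 α-methylene lactone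
Product: 27 α-methyl lactone (C15 β-CH3)
Conditions: H2 (1 atm), RhCl(PPh3)3 (10 mol %), benzene–EtOH, rt
Reagents that add atoms: none
Why: Homogeneous hydrogenation of the exocyclic alkene, with hydrogen expected on the α face, opposite the β-disposed C3 arm and C2 silyloxy group, so that the C15 methyl ends up β; the rhodium catalyst neither isomerises the alkene nor cleaves the C–Br bond, and if the other face were preferred, methylation of the enolate of 23 with MeI would use the same bias to give 27.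

Step 17
Reactants: 27 α-methyl lactone
Product: 29 C16 acetoxy oxepane (both C16 epimers), via aluminium hemiacetal 28 (not isolated)
Conditions: i-Bu2AlH, CH2Cl2, −78 °C; then pyridine, DMAP, Ac2O, −78 to 0 °C
Reagents that add atoms: acetic anhydride, CC(=O)OC(C)=O
Why: Reductive acetylation: the aluminium hemiacetal formed at −78 °C is stable to ring opening and is acetylated in situ, which keeps the seven-membered ring closed.

Step 18
Reactants: 29 C16 acetoxy oxepane
Product: 31 oxepane bromide (C16 methylene), via oxocarbenium ion 30 (not isolated)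
Conditions: Et3SiH, TMSOTf (0.2 equiv), CH2Cl2, −78 °C
Reagents that add atoms: none
Why: Lewis-acid ionisation of the anomeric acetate and silane reduction of the cyclic oxocarbenium ion (reductive deoxygenation of a lactol ester); C16 is not stereogenic and the lactone is gone before the C2 hydroxyl is ever freed, which rules out translactonisation.

Step 19
Reactants: 31 oxepane bromide; 32 2-bromo-3-(trimethylsilyl)prop-1-ene
Product: 33 allylsilane (arm C4–C6 ending in C7(=CH2)CH2SiMe3)
Conditions: 32, Mg, THF, 45 °C; then 31, Li2CuCl4 (5 mol %), NMP, THF, 0 °C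
Reagents that add atoms: none
Why: Copper-catalysed cross-coupling of a primary alkyl bromide with an alkenyl Grignard reagent forms C6–C7; no carbonyl group remains in 31 to compete.

Step 20
Reactants: 33 allylsilane
Product: 34 C9 aldehyde
Conditions: (COCl)2, DMSO, CH2Cl2, −78 to −40 °C; then iPr2NEt, −78 to 0 °C
Reagents that add atoms: none
Why: Swern oxidation applied directly to the primary triethylsilyl ether, which is cleaved and oxidised while the secondary TES ether, the TBS ethers and the allylsilane persist; the hindered amine at low temperature guards C10 against epimerisation.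

Step 21
Reactants: 34 C9 aldehyde
Product: 37 methyl acetal (tetrahydrofuran O–C2–C1–C10–C9 with C9 OMe; both anomers), via hydroxy aldehyde 35 (not isolated), via lactol 36 (not isolated)
Conditions: PPTS, MeOH, rt to 35 °C
Reagents that add atoms: methanol, CO
Why: Acid methanolysis removes the C2 triethylsilyl ether, the freed hydroxyl adds to the C9 aldehyde (5-exo-trig hemiacetal formation, possible now that the flexible oxepane has replaced the rigid decalone) and acetal exchange gives the mixed cyclic acetal; the TBS ethers and the allylsilane tolerate the mild acid.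

Step 22
Reactants: 37 methyl acetal
Product: 39 tetracyclic bis-TBS ether (oxonane closed; exocyclic methylene on C7), via oxocarbenium ion 38 (not isolated)
Conditions: TMSOTf (0.3 equiv), CH2Cl2 (0.002 M), −78 to −40 °C
Reagents that add atoms: none
Why: Intramolecular Hosomi–Sakurai reaction, in which the bicyclic oxocarbenium ion is attacked at C9 by the allylsilane terminus (nine-membered ring, endo with respect to the C=O+ bond) and loss of the silyl group leaves the C7 methylene; the arm is anchored at C3 next to the ring oxygen and can only reach the face of C9 that places C8 cis to C3, which sets C9.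

Step 23
Reactants: 39 tetracyclic bis-TBS ether
Product: 40 tetracyclic 11,12-diol
Conditions: Bu4NF, THF, 50 °C
Reagents that add atoms: none
Why: Fluoride desilylation; the secondary ether goes first and the tertiary one follows on warming, while the ether rings and the exocyclic alkene are inert to fluoride.

Step 24
Reactants: 40 tetracyclic 11,12-diol; 41 octanoyl chloride
Product: 42 target CNP0286133.1 (C12 octanoate; free C11 tertiary alcohol)
Conditions: 41, pyridine, DMAP (cat.), CH2Cl2, 0 °C to rt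
Reagents that add atoms: none
Why: Acylation with an acid chloride under nucleophilic catalysis esterifies the secondary C12 hydroxyl and leaves the tertiary C11 hydroxyl untouched.

**Compound list**

1 | (tert-butyldimethylsilyloxy)acetaldehyde | O=CCO[Si](C)(C)C(C)(C)C | starting material
2 | 3-(triphenylphosphoranylidene)butan-2-one | CC(=O)C(C)=P(c1ccccc1)(c1ccccc1)c1ccccc1 | starting material
3 | (E)-5-(TBSO)-3-methylpent-3-en-2-one | CC(=O)/C(C)=C/CO[Si](C)(C)C(C)(C)C | intermediate
4 | (E)-2,5-bis(TBSO)-3-methylpenta-1,3-diene | C=C(O[Si](C)(C)C(C)(C)C)/C(C)=C/CO[Si](C)(C)C(C)(C)C | intermediate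
5 | pent-1-yn-3-one | CCC(=O)C#C | starting material
6 | 1-[(6R)-4-(TBSO)-6-(TBSO-methyl)-5-methylcyclohexa-1,4-dien-1-yl]propan-1-one | CCC(=O)C1=CCC(O[Si](C)(C)C(C)(C)C)=C(C)[C@H]1CO[Si](C)(C)C(C)(C)C | intermediate
7 | silyloxy epoxide of 6 (C11–C12 β-epoxide, OTBS kept on C12) | CCC(=O)C1=CC[C@]2(O[Si](C)(C)C(C)(C)C)O[C@]2(C)[C@H]1CO[Si](C)(C)C(C)(C)C | intermediate
8 | α-silyloxy ketone (C12 ketone, C11 β-OTBS and α-CH3, C10 α-CH2OTBS, C1=C14 enone) | CCC(=O)C1=CCC(=O)[C@](C)(O[Si](C)(C)C(C)(C)C)[C@H]1CO[Si](C)(C)C(C)(C)C | intermediate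
9 | C12 β-alcohol of 8 (C11 and C12 oxygens cis) | CCC(=O)C1=CC[C@H](O)[C@](C)(O[Si](C)(C)C(C)(C)C)[C@H]1CO[Si](C)(C)C(C)(C)C | intermediate
10 | tris-TBS enone (1-propanoylcyclohexene, C11 β-OTBS, C12 β-OTBS, C10 α-CH2OTBS) | CCC(=O)C1=CC[C@H](O[Si](C)(C)C(C)(C)C)[C@](C)(O[Si](C)(C)C(C)(C)C)[C@H]1CO[Si](C)(C)C(C)(C)C | intermediate
11 | dimethyl malonate | COC(=O)CC(=O)OC | starting material
12 | keto ester (trans-fused 3-methyl-2,16-dione with CO2Me on C15) | CC1C(=O)C(C(=O)OC)[C@@H]2C[C@H](O[Si](C)(C)C(C)(C)C)[C@](C)(O[Si](C)(C)C(C)(C)C)[C@@H](CO[Si](C)(C)C(C)(C)C)[C@H]2C1=O | intermediate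
13 | keto acid (CO2H on C15) | CC1C(=O)C(C(O)=O)[C@@H]2C[C@H](O[Si](C)(C)C(C)(C)C)[C@](C)(O[Si](C)(C)C(C)(C)C)[C@@H](CO[Si](C)(C)C(C)(C)C)[C@H]2C1=O | intermediate
14 | trans-decalin-2,16-dione with C3 methyl (H-1 β, H-14 α) | CC1C(=O)C[C@@H]2C[C@H](O[Si](C)(C)C(C)(C)C)[C@](C)(O[Si](C)(C)C(C)(C)C)[C@@H](CO[Si](C)(C)C(C)(C)C)[C@H]2C1=O | intermediate
15 | acrolein (prop-2-enal) | C=CC=O | starting material
16 | C3-quaternary dione aldehyde (C3 β-CH2CH2CHO, α-CH3) | O=CCC[C@]1(C)C(=O)C[C@@H]2C[C@H](O[Si](C)(C)C(C)(C)C)[C@](C)(O[Si](C)(C)C(C)(C)C)[C@@H](CO[Si](C)(C)C(C)(C)C)[C@H]2C1=O | intermediate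
17 | C6 alcohol | OCCC[C@]1(C)C(=O)C[C@@H]2C[C@H](O[Si](C)(C)C(C)(C)C)[C@](C)(O[Si](C)(C)C(C)(C)C)[C@@H](CO[Si](C)(C)C(C)(C)C)[C@H]2C1=O | intermediate
18 | C6 bromide (3-bromopropyl arm) | BrCCC[C@]1(C)C(=O)C[C@@H]2C[C@H](O[Si](C)(C)C(C)(C)C)[C@](C)(O[Si](C)(C)C(C)(C)C)[C@@H](CO[Si](C)(C)C(C)(C)C)[C@H]2C1=O | intermediate
19 | C9 alcohol (free hydroxymethyl on C10) | BrCCC[C@]1(C)C(=O)C[C@@H]2C[C@H](O[Si](C)(C)C(C)(C)C)[C@](C)(O[Si](C)(C)C(C)(C)C)[C@@H](CO)[C@H]2C1=O | intermediate
20 | diol (C2 β-OH, C9 OH, C16 ketone) | BrCCC[C@]1(C)C(=O)C[C@@H]2C[C@H](O[Si](C)(C)C(C)(C)C)[C@](C)(O[Si](C)(C)C(C)(C)C)[C@@H](CO)[C@H]2[C@@H]1O | intermediate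
21 | bis-TES ether with C16 ketone (Baeyer–Villiger substrate) | BrCCC[C@]1(C)C(=O)C[C@@H]2C[C@H](O[Si](C)(C)C(C)(C)C)[C@](C)(O[Si](C)(C)C(C)(C)C)[C@@H](CO[Si](CC)(CC)CC)[C@H]2[C@@H]1O[Si](CC)(CC)CC | intermediate
22 | Criegee adduct (C16 hydroxy 3-chloroperbenzoate) | BrCCC[C@]1(C)C(O)(OOC(=O)c3cccc(Cl)c3)C[C@@H]2C[C@H](O[Si](C)(C)C(C)(C)C)[C@](C)(O[Si](C)(C)C(C)(C)C)[C@@H](CO[Si](CC)(CC)CC)[C@H]2[C@@H]1O[Si](CC)(CC)CC | intermediate
23 | oxepan-2-one (oxygen between C3 and C16) | BrCCC[C@]1(C)OC(=O)C[C@@H]2C[C@H](O[Si](C)(C)C(C)(C)C)[C@](C)(O[Si](C)(C)C(C)(C)C)[C@@H](CO[Si](CC)(CC)CC)[C@H]2[C@@H]1O[Si](CC)(CC)CC | intermediate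
24 | Mannich base (CH2NMe2 on C15) | BrCCC[C@]1(C)OC(=O)C(CN(C)C)[C@@H]2C[C@H](O[Si](C)(C)C(C)(C)C)[C@](C)(O[Si](C)(C)C(C)(C)C)[C@@H](CO[Si](CC)(CC)CC)[C@H]2[C@@H]1O[Si](CC)(CC)CC | intermediate
25 | trimethylammonium iodide of 24 | BrCCC[C@]1(C)OC(=O)C(C[N+](C)(C)C)[C@@H]2C[C@H](O[Si](C)(C)C(C)(C)C)[C@](C)(O[Si](C)(C)C(C)(C)C)[C@@H](CO[Si](CC)(CC)CC)[C@H]2[C@@H]1O[Si](CC)(CC)CC.[I-] | intermediate
26 | α-methylene lactone (C15=CH2) | BrCCC[C@]1(C)OC(=O)C(=C)[C@@H]2C[C@H](O[Si](C)(C)C(C)(C)C)[C@](C)(O[Si](C)(C)C(C)(C)C)[C@@H](CO[Si](CC)(CC)CC)[C@H]2[C@@H]1O[Si](CC)(CC)CC | intermediate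
27 | α-methyl lactone (C15 β-CH3) | BrCCC[C@]1(C)OC(=O)[C@H](C)[C@@H]2C[C@H](O[Si](C)(C)C(C)(C)C)[C@](C)(O[Si](C)(C)C(C)(C)C)[C@@H](CO[Si](CC)(CC)CC)[C@H]2[C@@H]1O[Si](CC)(CC)CC | intermediate
28 | diisobutylaluminium hemiacetal at C16 | BrCCC[C@]1(C)OC(O[Al](CC(C)C)CC(C)C)[C@H](C)[C@@H]2C[C@H](O[Si](C)(C)C(C)(C)C)[C@](C)(O[Si](C)(C)C(C)(C)C)[C@@H](CO[Si](CC)(CC)CC)[C@H]2[C@@H]1O[Si](CC)(CC)CC | intermediate
29 | C16 acetoxy oxepane (both epimers) | BrCCC[C@]1(C)OC(OC(C)=O)[C@H](C)[C@@H]2C[C@H](O[Si](C)(C)C(C)(C)C)[C@](C)(O[Si](C)(C)C(C)(C)C)[C@@H](CO[Si](CC)(CC)CC)[C@H]2[C@@H]1O[Si](CC)(CC)CC | intermediate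
30 | C16 oxocarbenium triflate | BrCCC[C@]1(C)[O+]=C[C@H](C)[C@@H]2C[C@H](O[Si](C)(C)C(C)(C)C)[C@](C)(O[Si](C)(C)C(C)(C)C)[C@@H](CO[Si](CC)(CC)CC)[C@H]2[C@@H]1O[Si](CC)(CC)CC.[O-]S(=O)(=O)C(F)(F)F | intermediate
31 | oxepane bromide (C16 methylene) | BrCCC[C@]1(C)OC[C@H](C)[C@@H]2C[C@H](O[Si](C)(C)C(C)(C)C)[C@](C)(O[Si](C)(C)C(C)(C)C)[C@@H](CO[Si](CC)(CC)CC)[C@H]2[C@@H]1O[Si](CC)(CC)CC | intermediate
32 | 2-bromo-3-(trimethylsilyl)prop-1-ene | C=C(Br)C[Si](C)(C)C | starting material
33 | allylsilane (arm ending in C7(=CH2)CH2SiMe3) | C=C(C[Si](C)(C)C)CCC[C@]1(C)OC[C@H](C)[C@@H]2C[C@H](O[Si](C)(C)C(C)(C)C)[C@](C)(O[Si](C)(C)C(C)(C)C)[C@@H](CO[Si](CC)(CC)CC)[C@H]2[C@@H]1O[Si](CC)(CC)CC | intermediate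
34 | C9 aldehyde | C=C(C[Si](C)(C)C)CCC[C@]1(C)OC[C@H](C)[C@@H]2C[C@H](O[Si](C)(C)C(C)(C)C)[C@](C)(O[Si](C)(C)C(C)(C)C)[C@@H](C=O)[C@H]2[C@@H]1O[Si](CC)(CC)CC | intermediate
35 | C2 hydroxy C9 aldehyde | C=C(C[Si](C)(C)C)CCC[C@]1(C)OC[C@H](C)[C@@H]2C[C@H](O[Si](C)(C)C(C)(C)C)[C@](C)(O[Si](C)(C)C(C)(C)C)[C@@H](C=O)[C@H]2[C@@H]1O | intermediate
36 | lactol (tetrahydrofuran closed, C9 OH) | C=C(C[Si](C)(C)C)CCC[C@]1(C)OC[C@H](C)[C@@H]2C[C@H](O[Si](C)(C)C(C)(C)C)[C@](C)(O[Si](C)(C)C(C)(C)C)[C@@H]3[C@H]2[C@@H]1OC3O | intermediate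
37 | methyl acetal (C9 OMe, both anomers) | C=C(C[Si](C)(C)C)CCC[C@]1(C)OC[C@H](C)[C@@H]2C[C@H](O[Si](C)(C)C(C)(C)C)[C@](C)(O[Si](C)(C)C(C)(C)C)[C@@H]3[C@H]2[C@@H]1OC3OC | intermediate
38 | C9 oxocarbenium triflate | C=C(C[Si](C)(C)C)CCC[C@]1(C)OC[C@H](C)[C@@H]2C[C@H](O[Si](C)(C)C(C)(C)C)[C@](C)(O[Si](C)(C)C(C)(C)C)[C@@H]3[C@H]2[C@@H]1[O+]=C3.[O-]S(=O)(=O)C(F)(F)F | intermediate
39 | tetracyclic bis-TBS ether (oxonane closed, C7 exocyclic methylene) | C=C1CCC[C@]2(C)OC[C@H](C)[C@@H]3C[C@H](O[Si](C)(C)C(C)(C)C)[C@](C)(O[Si](C)(C)C(C)(C)C)[C@@H]4[C@H]3[C@@H]2O[C@H]4C1 | intermediate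
40 | tetracyclic 11,12-diol | C=C1CCC[C@]2(C)OC[C@H](C)[C@@H]3C[C@H](O)[C@](C)(O)[C@@H]4[C@H]3[C@@H]2O[C@H]4C1 | intermediate
41 | octanoyl chloride | CCCCCCCC(Cl)=O | starting material
42 | CNP0286133.1 (C12 octanoate, C11 tertiary alcohol) | C=C1CCC[C@]2(C)OC[C@H](C)[C@@H]3C[C@H](OC(=O)CCCCCCC)[C@](C)(O)[C@@H]4[C@H]3[C@@H]2O[C@H]4C1 | target

**Count**

Total steps: 24. Longest linear sequence: 24 steps (from 1 and 2 to 42); 5, 11, 15, 32 and 41 enter as purchased reagents.

**Steps most likely to fail, with fallbacks**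

Step 22 (nine-membered ring closure). Protodesilylation of the allylsilane, or proton loss from the oxocarbenium ion to an enol ether, may outrun the slow medium-ring cyclisation. The fallback makes the C8–C9 bond intermolecularly and closes the ring at C6–C7. It leaves the route at bromide 31. KOtBu in DMSO eliminates HBr to the terminal alkene F1. The conditions of steps 20 and 21 then give the aldehyde F2 and the methyl acetal F3. TMSOTf-promoted addition of 2-bromo-3-(trimethylsilyl)prop-1-ene 32 on the convex face of the bicyclic oxocarbenium ion should give the C9 2-bromoallyl tetrahydrofuran F4 with C8 cis to C3. 9-BBN hydroborates the monosubstituted alkene to the B-alkyl borane F5. An intramolecular B-alkyl Suzuki–Miyaura coupling (Pd(dppf)Cl2, AsPh3, Cs2CO3, DMF–THF–H2O, high dilution) joins C6 to C7 and comes back to the route at 39.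

Step 12 (directed reduction at C2). The hydroxy ketone may rest as its C2 hemiketal, so that no alkoxyborohydride forms and hydride is delivered slowly or to C16. The fallback ties the hydride to the C9 oxygen covalently. It leaves the route at 19. 1,1,3,3-Tetramethyldisilazane gives the dimethylsilyl ether F6, which can no longer close to the hemiketal. BF3·OEt2 (cat.) in CH2Cl2 at −78 °C triggers intramolecular hydrosilylation of the C2 ketone from the α face to the cyclic siloxane F7. HF·pyridine then releases the diol and the route is rejoined at 20.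

Step 3 (enantioselective cycloaddition). Protodesilylation of the acid-labile dienol silyl ether by the Brønsted-acidic boron catalyst, or a stepwise Mukaiyama–Michael pathway, may erode yield and enantioselectivity. The fallback uses a two-point-binding dienophile under a neutral copper catalyst. It leaves the route at diene 4. Cycloaddition with 1-(3,5-dimethylpyrazol-1-yl)prop-2-yn-1-one F8 (from propiolic acid and 3,5-dimethylpyrazole with DCC), catalysed by Cu(NTf2)2 and 2,2'-isopropylidenebis(4-tert-butyl-2-oxazoline) (ligand enantiomer chosen for (R)-C10), gives the acyl pyrazole F9. EtMgBr in THF at −78 °C converts the acyl pyrazole into the ethyl ketone, and the route is rejoined at 6.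

**Further compounds**

F1 | step 22 | terminal alkene (allyl arm on C3; bis-TES) | C=CC[C@]1(C)OC[C@H](C)[C@@H]2C[C@H](O[Si](C)(C)C(C)(C)C)[C@](C)(O[Si](C)(C)C(C)(C)C)[C@@H](CO[Si](CC)(CC)CC)[C@H]2[C@@H]1O[Si](CC)(CC)CC
F2 | step 22 | aldehyde (C9 CHO, allyl arm) | C=CC[C@]1(C)OC[C@H](C)[C@@H]2C[C@H](O[Si](C)(C)C(C)(C)C)[C@](C)(O[Si](C)(C)C(C)(C)C)[C@@H](C=O)[C@H]2[C@@H]1O[Si](CC)(CC)CC
F3 | step 22 | methyl acetal (allyl arm, both anomers) | C=CC[C@]1(C)OC[C@H](C)[C@@H]2C[C@H](O[Si](C)(C)C(C)(C)C)[C@](C)(O[Si](C)(C)C(C)(C)C)[C@@H]3[C@H]2[C@@H]1OC3OC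
F4 | step 22 | C9 2-bromoallyl tetrahydrofuran (C8 cis to C3) | C=CC[C@]1(C)OC[C@H](C)[C@@H]2C[C@H](O[Si](C)(C)C(C)(C)C)[C@](C)(O[Si](C)(C)C(C)(C)C)[C@@H]3[C@H]2[C@@H]1O[C@H]3CC(Br)=C
F5 | step 22 | B-alkyl borane (C6 bound to 9-BBN) | C(CC[C@]1(C)OC[C@H](C)[C@@H]2C[C@H](O[Si](C)(C)C(C)(C)C)[C@](C)(O[Si](C)(C)C(C)(C)C)[C@@H]3[C@H]2[C@@H]1O[C@H]3CC(Br)=C)B1C2CCCC1CCC2
F6 | step 12 | dimethylsilyl ether of 19 (C9 O–SiHMe2) | BrCCC[C@]1(C)C(=O)C[C@@H]2C[C@H](O[Si](C)(C)C(C)(C)C)[C@](C)(O[Si](C)(C)C(C)(C)C)[C@@H](CO[SiH](C)C)[C@H]2C1=O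
F7 | step 12 | cyclic siloxane (C2–O–SiMe2–O–C9) | BrCCC[C@]1(C)C(=O)C[C@@H]2C[C@H](O[Si](C)(C)C(C)(C)C)[C@](C)(O[Si](C)(C)C(C)(C)C)[C@@H]3[C@H]2[C@@H]1O[Si](C)(C)OC3
F8 | step 3 | 1-(3,5-dimethylpyrazol-1-yl)prop-2-yn-1-one | C#CC(=O)n1nc(C)cc1C
F9 | step 3 | acyl pyrazole cycloadduct ((R) at C10) | Cc1cc(C)n(n1)C(=O)C1=CCC(O[Si](C)(C)C(C)(C)C)=C(C)[C@H]1CO[Si](C)(C)C(C)(C)C
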